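The numbers belong to no real substance, and the outcome is calculated.

At 3.0 min we read how much E.Q stands in the flasks.

common to all: J 4.90 mM; D 9.80 mM; time 3.0 min

| charge | E | Q | remark | temperature |
|---|---|---|---|---|
| west | 49 mM (fed, over 2.0 min) | 49.0 mM | the addition at 15 °C, then warmed to 35 °C; the feed brings no volume worth counting |  |
| north | 49 mM (fed, over 2.0 min) | 49.0 mM | all else is in the flask from the start; the feed brings no volume worth counting | 35 °C |
| south-west | 49 mM | 49.0 mM (fed, over 2.0 min) | all else is in the flask from the start; the feed brings no volume worth counting | 35 °C |
| south | 49 mM | 49.0 mM | everything together at the start at 15 °C, warmed to 35 °C at 2.0 min |  |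

    E + D → E.D (k1 = 7.28 M⁻¹ s⁻¹, Ea1 = 47.0 kJ mol⁻¹)
    Q → Z (k2 = 0.0195 s⁻¹, Ea2 = 94.0 kJ mol⁻¹)
    E + J → E.J (k3 = 28.1 M⁻¹ s⁻¹, Ea3 = 48.0 kJ mol⁻¹)
    E + Q → E.Q (k4 = 4.65 M⁻¹ s⁻¹, Ea4 = 53.0 kJ mol⁻¹)
    (constants at 35 °C)

- all constants are for 35 °C and move with temperature by the activation energies

* the flask that comes out highest in amount of E.Q, in percent of the E charged, or "all alike" when all lie within 1.5 percentage points (west / north / south-west / south / all alike)
* E.Q at the end, in percent of the E charged, west
* E.Q at the end, in percent of the E charged, north
* E.Q at the end, in percent of the E charged, south-west
* E.Q at the end, in percent of the E charged, south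

**The budget.** We count what is left, not what is made. Per mM, J binds E faster than Q does, and so does D. If we take J and D as fully served, the E left for Q is 34.3 mM. That leaves 14.7 mM of Q that can fall apart to Z without costing E.Q.

**Enough Q.** In south-west, with E at that level, capture of Q runs 8.18 times as fast as its decay. In south, capture starts 35 times as fast as decay at 15 °C, and cooling slows decay more than capture. West is fed in the same cold. So we commit to 70.0% for west, 70.0% for south-west and 70.0% for south. This budget does not part these flasks, so our reckoning stops short of a winner.

**Tie level.** North is fed E at 24.5 mM min⁻¹ at 35 °C, while Q decays from the first moment. We give J and D the first of the feed, which takes 36.0 s. Decay leaves about half of Q over that time, or 24.3 mM.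

After that, we take E to be bound as fast as it arrives, the quasi-steady state. Q then loses the feed and its decay together. We define the tie level as the feed rate of E divided by the decay constant of Q, 20.9 mM: the cQ at which decay removes Q as fast as the feed brings E. Above it, decay takes Q faster than the feed can bind it, and north's charge of Q stands at 2.34 times this level.

The sum of cQ and the tie level shrinks exponentially with k2, and in this reckoning cQ reaches zero when that sum has fallen to the tie level. That takes 39.5 s, which ends within the feed. The E bound in that time is 16.1 mM, so we commit to 32.9% for north.

**The forecast.** It gives 68% for west, 32% for north, 68% for south-west and 70.5% for south, and it names south as highest, calling that lead “thin on a rough mental estimate”. The choice of a winner is the forecast's, not ours.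

**At the reading.** The simulation puts south highest, with 71.1%, against 68.1% for west, 67.7% for south-west and 32.6% for north. North ended with Z at 33.0 mM against E.Q at 16.0 mM, and its charge of Q stood above the tie level. With the tie level held, our reckoning for north gains 4.9 percentage points at 60.0 mM of Q and loses 4.9 points at 39.2 mM, and the simulated north moved by 5 points at each of those charges.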